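**Plan**

- Retrosynthesis: the four C-propionyl bonds are removed first, then the four O-methyl groups. Each terminal ring is then cut twice (acyl-bearing carbon to the enol carbon on the bridge side; bridge-bearing carbon to the enol carbon next to CMe2), leaving a bis(dihydrocoumarin) and two molecules of methyl 2,2-dimethylacetoacetate. The central Ar–CH2–Ar bonds go back to formaldehyde, each lactone to 3,5-dimethoxyphenol and acrylic acid.
- Enabling feature: the bridge-bearing enolic carbon of a terminal ring, its CH2 bridge and the ortho oxygen of the neighbouring inner arene are C3, C4 and O1 of a 3,4-dihydrocoumarin. The lactone carbonyl C2 becomes the ring carbon between the bridge-bearing and the acyl-bearing carbons.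
- Forward order: the lactone rings are fused to the arenes, the arenes are joined through the central CH2, one operation opens both lactones and closes both carbocyclic terminal rings, and demethylation followed by fourfold C-propionylation completes the four-ring chain.
- Stereochemistry: the target has no stereocentre and no stereogenic double bond, so none has to be set.

Key step: step 3

Remark 1: electrophiles are taken to enter 5,7-dimethoxychroman-2-one at C8 (ortho to the 7-methoxy and para to the 5-methoxy group, less hindered than C6), so the bis-lactone is formulated as the 8,8'-linked isomer. A C6-linked isomer would converge on the same compound 11 in step 4, because demethylation makes the three oxygens of each inner ring equivalent.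

Remark 2: the enolised trione rings are written as one tautomer; the tautomeric mixture is meant.

**Route**

Step 1
Reactants: 1 3,5-dimethoxyphenol; 2 acrylic acid
Product: 4 5,7-dimethoxychroman-2-one, via 3-(2-hydroxy-4,6-dimethoxyphenyl)propanoic acid 3 (not isolated)
Conditions: acrylic acid (1.5 equiv), sulfonated polystyrene resin (ArSO3H, H+ form), toluene, reflux, Dean–Stark trap
Reagents that add atoms: none
Why: Acid-catalysed Friedel–Crafts conjugate hydroarylation of acrylic acid at one of the two equivalent carbons ortho to the hydroxyl, followed by lactonisation of acid 3 with azeotropic removal of water, is a known route from electron-rich phenols to dihydrocoumarins; a para-alkylated acid cannot lactonise and would be removed by a bicarbonate wash.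

Step 2
Reactants: 4 5,7-dimethoxychroman-2-one (two equivalents); 5 formaldehyde (as paraformaldehyde)
Product: 7 8,8'-methylenebis(5,7-dimethoxychroman-2-one), via 8-(hydroxymethyl)-5,7-dimethoxychroman-2-one 6 (not isolated)
Conditions: (CH2O)n (0.5 equiv), CF3CO2H, CH2Cl2, 0 °C to rt
Reagents that add atoms: none
Why: Acid-mediated hydroxymethylation followed by Friedel–Crafts benzylation (diarylmethane formation of the phenol–formaldehyde type) should take place at the most activated and least hindered ring carbon, C8, and half an equivalent of formaldehyde lets the benzylic cation from 6 be captured by a second molecule of 4 instead of building chains.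

Step 3
Reactants: 7 8,8'-methylenebis(5,7-dimethoxychroman-2-one); 8 methyl 2,2-dimethylacetoacetate (two equivalents incorporated)
Product: 10 bis[2-hydroxy-4,6-dimethoxy-3-((2,6-dihydroxy-3,3-dimethyl-4-oxocyclohexa-1,5-dien-1-yl)methyl)phenyl]methane, via acyclic bis(diketo ester) 9 (not isolated)
Conditions: 8 (4.5 equiv), LiN(iPr)2 (4.5 equiv), THF, −78 °C; then 7 in THF, −78 to −20 °C; then LiN(iPr)2 (5 equiv), −78 to 0 °C; cold 1 M HCl
Reagents that add atoms: none
Why: Proposed new method: the lithium enolate of 8, formed at the acetyl methyl (its only enolisable carbon), adds to each aryl lactone carbonyl and expels the phenoxide, a second equivalent of enolate taking the acidic proton of the new 1,3-diketone to give bis(diketonate) 9; the added amide base then removes the only γ-proton each diketonate has, at the former lactone C3, and this carbanion attacks the α,α-dimethyl ester with loss of methoxide, which deprotonates the new trione and makes the sequence irreversible. The closest known reactions are the Claisen acylation of ketone enolates by aryl esters such as dihydrocoumarins and the γ-acylation of 1,3-diketone dianions by esters, here intramolecular as in the Dieckmann-type closure of 3,5-dioxoalkanoates to cyclohexane-1,3,5-triones. Each of the two carbocycles closes in a 6-(enolendo)-exo-trig mode, which is allowed for enolates and is helped by the gem-dimethyl group. No stereocentre is formed. The step needs carbon attack on the lactone and on the ester and a single site of enolisation at each stage: the quaternary CMe2 carbon leaves one enolisable methyl in 8 and one γ-CH2 in 9, the phenoxide leaving group is too weak a nucleophile to cause retro-Claisen cleavage of 8, and a lactone enolate, should it form, would collapse to a ketene that the same enolate acylates to the same diketonate.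

Step 4
Reactants: 10 bis[2-hydroxy-4,6-dimethoxy-3-((2,6-dihydroxy-3,3-dimethyl-4-oxocyclohexa-1,5-dien-1-yl)methyl)phenyl]methane
Product: 11 bis[2,4,6-trihydroxy-3-((2,6-dihydroxy-3,3-dimethyl-4-oxocyclohexa-1,5-dien-1-yl)methyl)phenyl]methane
Conditions: BBr3 (12 equiv), CH2Cl2, −78 °C to rt; then H2O, 0 °C; handled under argon
Reagents that add atoms: none
Why: Lewis-acid cleavage of aryl methyl ethers by BBr3 (bromide attacks the methyl group of the boron–ether adduct) should remove all four methyl groups at low temperature, while the diarylmethane bridges and the enolised triones, held as boron aryloxides and enolates, are released unchanged on hydrolysis.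

Step 5
Reactants: 11 bis[2,4,6-trihydroxy-3-((2,6-dihydroxy-3,3-dimethyl-4-oxocyclohexa-1,5-dien-1-yl)methyl)phenyl]methane
Product: 12 bis[2,4,6-trihydroxy-5-propanoyl-3-((2,6-dihydroxy-3,3-dimethyl-4-oxo-5-propanoylcyclohexa-1,5-dien-1-yl)methyl)phenyl]methane (CNP0541376.0)
Conditions: EtCO2H (8 equiv), BF3·OEt2, 60–70 °C, argon; then H2O, 50 °C
Reagents that add atoms: propionic acid, CCC(=O)O
Why: Friedel–Crafts C-acylation with a carboxylic acid in BF3·OEt2, the standard entry to acylphloroglucinols, should fill the single free nucleophilic carbon of each ring (the inner rings are 2,4-dialkylphloroglucinols and the enolised terminal rings react as their non-aromatic, filicinic acid type counterparts), each new ketone being held as a deactivated BF2 chelate until hydrolysis so that every ring is acylated once.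

**Compound list**

1 | 3,5-dimethoxyphenol | COc1cc(O)cc(OC)c1 | starting material
2 | acrylic acid | C=CC(=O)O | starting material
3 | 3-(2-hydroxy-4,6-dimethoxyphenyl)propanoic acid | COc1cc(O)c(CCC(=O)O)c(OC)c1 | intermediate
4 | 5,7-dimethoxychroman-2-one | COc1cc(OC)c2CCC(=O)Oc2c1 | intermediate
5 | formaldehyde (used as paraformaldehyde) | C=O | starting material
6 | 8-(hydroxymethyl)-5,7-dimethoxychroman-2-one | COc1cc(OC)c2CCC(=O)Oc2c1CO | intermediate
7 | 8,8'-methylenebis(5,7-dimethoxychroman-2-one) | COc1cc(OC)c2CCC(=O)Oc2c1Cc1c(OC)cc(OC)c2CCC(=O)Oc12 | intermediate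
8 | methyl 2,2-dimethylacetoacetate (methyl 2,2-dimethyl-3-oxobutanoate) | CC(=O)C(C)(C)C(=O)OC | starting material
9 | dimethyl 7,7'-[methylenebis(2-hydroxy-4,6-dimethoxy-3,1-phenylene)]bis(2,2-dimethyl-3,5-dioxoheptanoate) | COC(=O)C(C)(C)C(=O)CC(=O)CCc1c(OC)cc(OC)c(Cc2c(O)c(CCC(=O)CC(=O)C(C)(C)C(=O)OC)c(OC)cc2OC)c1O | intermediate
10 | bis[2-hydroxy-4,6-dimethoxy-3-((2,6-dihydroxy-3,3-dimethyl-4-oxocyclohexa-1,5-dien-1-yl)methyl)phenyl]methane | COc1cc(OC)c(CC2=C(O)C(C)(C)C(=O)C=C2O)c(O)c1Cc1c(O)c(CC2=C(O)C(C)(C)C(=O)C=C2O)c(OC)cc1OC | intermediate
11 | bis[2,4,6-trihydroxy-3-((2,6-dihydroxy-3,3-dimethyl-4-oxocyclohexa-1,5-dien-1-yl)methyl)phenyl]methane | Oc1cc(O)c(CC2=C(O)C(C)(C)C(=O)C=C2O)c(O)c1Cc1c(O)c(CC2=C(O)C(C)(C)C(=O)C=C2O)c(O)cc1O | intermediate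
12 | bis[2,4,6-trihydroxy-5-propanoyl-3-((2,6-dihydroxy-3,3-dimethyl-4-oxo-5-propanoylcyclohexa-1,5-dien-1-yl)methyl)phenyl]methane (CNP0541376.0) | CCC(=O)C1=C(O)C(Cc2c(O)c(Cc3c(O)c(CC4=C(O)C(C)(C)C(=O)C(C(=O)CC)=C4O)c(O)c(C(=O)CC)c3O)c(O)c(C(=O)CC)c2O)=C(O)C(C)(C)C1=O | target

**Step count**

Total steps: 5. Longest linear sequence: 5 steps (1 → 4 → 7 → 10 → 11 → 12).

**Steps most likely to fail**

1. Step 3 (the proposed method).
   - Risk: proton transfer from the lactone C3–H to the enolate may compete with carbonyl addition and divert material through a ketene to amide or oligomers. Acylation may stop after one lactone. The dianion may fail to close on the hindered ester, or may close through oxygen to a pyranone.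
   - Fallback with known chemistry, from 7 back to 11: ring-opening O-methylation of both lactones (K2CO3, MeI, MeOH–acetone, reflux) should give dimethyl 3,3'-[methylenebis(2,4,6-trimethoxy-3,1-phenylene)]dipropanoate F1, whose alkyl esters cannot eliminate to a ketene. Crossed Claisen condensation with the lithium enolate of 8 (excess, THF, −78 °C to rt) should give dimethyl 7,7'-[methylenebis(2,4,6-trimethoxy-3,1-phenylene)]bis(2,2-dimethyl-3,5-dioxoheptanoate) F2, which is isolated. NaOMe in MeOH at reflux should then close both rings under thermodynamic control, the trione anion being the sink, to bis[2,4,6-trimethoxy-3-((2,6-dihydroxy-3,3-dimethyl-4-oxocyclohexa-1,5-dien-1-yl)methyl)phenyl]methane F3. BBr3 cleaves all six methyl ethers and the sequence rejoins the route at 11.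

2. Step 5.
   - Risk: acid-promoted fission and scrambling of the three methylene bridges, cyclodehydration between hydroxyls that face each other across a bridge, and incomplete fourfold acylation of an air-sensitive polyphenol.
   - Fallback, from 10 to 12, with acylation moved ahead of deprotection so that the polyphenol is never exposed unacylated to hot Lewis acid: propionyl chloride and AlCl3 in CH2Cl2 (0 °C to rt) should acylate the free carbon of each dimethoxyphenol ring by Friedel–Crafts reaction and each enolised trione by acylation with Fries-type O-to-C migration. This gives bis[2-hydroxy-4,6-dimethoxy-5-propanoyl-3-((2,6-dihydroxy-3,3-dimethyl-4-oxo-5-propanoylcyclohexa-1,5-dien-1-yl)methyl)phenyl]methane F4. BBr3 then cleaves the four methyl ethers, each ortho to a new aryl ketone and so assisted by chelation, to give 12. A methyl ether lost early under AlCl3 is one the last step removes anyway.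

3. Step 2.
   - Risk: continued condensation through the remaining ring carbon to oligomers, and partial linkage through C6.
   - Fallback, from 4 back to 7, with one electrophilic carbon per pair and no free formaldehyde: Vilsmeier–Haack formylation (POCl3, DMF) should give 5,7-dimethoxy-2-oxochromane-8-carbaldehyde F5, purified as a single regioisomer. Reductive Friedel–Crafts benzylation of a second equivalent of 4 with F5 (Et3SiH, CF3CO2H, CH2Cl2) should then give 7.

**Further compounds**

F1 | step 3 | dimethyl 3,3'-[methylenebis(2,4,6-trimethoxy-3,1-phenylene)]dipropanoate | COC(=O)CCc1c(OC)cc(OC)c(Cc2c(OC)c(CCC(=O)OC)c(OC)cc2OC)c1OC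
F2 | step 3 | dimethyl 7,7'-[methylenebis(2,4,6-trimethoxy-3,1-phenylene)]bis(2,2-dimethyl-3,5-dioxoheptanoate) | COC(=O)C(C)(C)C(=O)CC(=O)CCc1c(OC)cc(OC)c(Cc2c(OC)c(CCC(=O)CC(=O)C(C)(C)C(=O)OC)c(OC)cc2OC)c1OC
F3 | step 3 | bis[2,4,6-trimethoxy-3-((2,6-dihydroxy-3,3-dimethyl-4-oxocyclohexa-1,5-dien-1-yl)methyl)phenyl]methane | COc1cc(OC)c(CC2=C(O)C(C)(C)C(=O)C=C2O)c(OC)c1Cc1c(OC)c(CC2=C(O)C(C)(C)C(=O)C=C2O)c(OC)cc1OC
F4 | step 5 | bis[2-hydroxy-4,6-dimethoxy-5-propanoyl-3-((2,6-dihydroxy-3,3-dimethyl-4-oxo-5-propanoylcyclohexa-1,5-dien-1-yl)methyl)phenyl]methane | CCC(=O)C1=C(O)C(Cc2c(O)c(Cc3c(O)c(CC4=C(O)C(C)(C)C(=O)C(C(=O)CC)=C4O)c(OC)c(C(=O)CC)c3OC)c(OC)c(C(=O)CC)c2OC)=C(O)C(C)(C)C1=O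
F5 | step 2 | 5,7-dimethoxy-2-oxochromane-8-carbaldehyde | COc1cc(OC)c2CCC(=O)Oc2c1C=O
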